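**Numbering.** Labdane numbering is used throughout. Ring A is C1–C5 and C10, ring B is C5–C10, and ring C is C8–C9–C11–C12–C13–C14–C15–O. C16 is the methyl group on C13. "α" is the face opposite the C10 methyl group.

## Analysis of the target

The target (C20H33BrO2) is a tricyclic labdane-type bromo ether. A trans-fused decalin (rings A and B) carries an eight-membered cyclic ether (ring C) across C8–C9, and the C13–C14 bond of ring C is a cis-epoxide. There are seven stereocentres: C3 (S, equatorial 3β-bromide), the contiguous set C5 (R, 5α-H), C10 (S, 10β-methyl), C9 (R, 9α-H, C11 β and equatorial) and C8 (R, 8α-oxygen equatorial, 8β-methyl axial), and the oxirane carbons C13 (R) and C14 (S). The 4β, 8β and 10β methyl groups are all axial on one face, and ring C is joined to ring B through two equatorial bonds. The sensitive groups are the secondary bromide next to quaternary C4 (elimination, or skeletal shift if ionised), the trisubstituted epoxide (acid-labile, with a transannular ether oxygen close by) and the tertiary C8–O bond. The difficulties are the stereotetrad C5/C10/C9/C8 with two fully substituted carbons, a medium-ring ether built on a tertiary carbinol, an equatorial bromide that cannot be made by substitution, and an epoxide face defined only by the shape of ring C. The strategy rests on ring B: C5, C10, C9 and C8 are the four termini of a diene C5=C6–C7=C8 (C8 bearing oxygen and methyl) and a dienophile C9=C10 (C10 bearing the angular methyl, C9 the future C11). The four carbons C1–C4 of ring A, with the C3 carbinol and the gem-dimethyl C4, are the tether between C10 and C5.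

## Retrosynthetic reasoning

**C2–H and C3–H (32 to 31).** The equatorial bromide lies beside quaternary C4, so displacement of a 3α leaving group is not realistic. The target 32 is taken back to the C2=C3 alkenyl bromide 31. The forward step is a radical hydrogenation by hydrogen-atom transfer, which keeps the halogen and delivers the last hydrogen axially. Doing this last means the alkyl bromide never meets a base or a hydride.

**Oxirane (31 to 30).** Epoxide 31 comes from diene 30 by peracid epoxidation of C13=C14. It must precede the radical hydrogenation, which would otherwise reduce the trisubstituted olefin. It follows the enolate and nickel chemistry so that the epoxide sees only one more step. The forward reaction has to select the electron-rich olefin over the alkenyl bromide, and one face of ring C.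

**C3 functional group (30 to 25).** Alkenyl bromide 30 is traced through enol triflate 29 to ketone 27, which can enolise only toward C2. Ketone 27 goes back through alcohol 26 to silyl ether 25. The C3 oxygen is the same atom that earlier serves as the stereocontrolling substituent of the tether.

**Ring C (25 to 21 + 22).** Ring C is opened at C13=C14 (ring-closing metathesis of diene 24) and then at O–C15 (alkylation of tertiary alcohol 21 with allyl bromide 22). The olefin is cut because an eight-membered ring can hold only the Z olefin, so the geometry needed for the cis-epoxide is automatic. The two chains also hang from the diequatorial C8–O and C9–C11 bonds of a rigid chair. The forward steps must etherify a hindered tertiary alcohol and close a trisubstituted olefin in a medium ring.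

**Side chain (21 to 14).** The 3-methylbut-3-enyl chain of 21 and 20 is taken back to methyl ketone 19. The C11–C12 bond is cut to a Wittig reaction of aldehyde 16 with stabilised ylide 17, giving enone 18. Carbonyl addition is chosen over substitution because C11 sits on a carbon flanked by two fully substituted centres. One hydrogenation of 18 saturates both C11=C12 and the C6=C7 olefin left by the cycloaddition. Aldehyde 16 comes from ester 14 through alcohol 15. The C8 oxygen stays silylated until the ketone has become an olefin, because a free 8-hydroxy group would add to the C13 carbonyl or cleave by retro-aldol reaction from the C11 aldehyde.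

**Rings A and B (14 to 13).** Octalin 14 is a cyclohexene (ring B, C6=C7) with an acceptor on C9 and oxygen on C8. Cutting C5–C10 and C8–C9 opens both rings and leads to acyclic triene 13. No other cut removes two rings, two C–C bonds and four stereocentres together, and the four centres are then encoded in three olefin geometries and one carbinol. The forward intramolecular Diels–Alder reaction has to pass through the ester-endo transition state on the diene face that keeps the C3 silyloxy group equatorial.

**Diene (13 to 10 + 11).** The dienol ether of 13 is the enol derivative of β,γ-unsaturated ketone 12, by soft enolisation toward the doubly activated C7. The C5=C6 bond of 12 is cut by cross-metathesis into vinyl compound 10 and ketone 11. Quaternary C4 prevents homodimerisation of 10 and enforces the E olefin.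

**C3–C4 (10 to 7 + 8).** Silyl ether 10 comes from alcohol 9, which is cut at C3–C4 to aldehyde 7 and allene 8. A catalytic enantioselective tert-prenylation forms this bond, the gem-dimethyl carbon and the one stereocentre not set by the cycloaddition.

**C1–C10 (7 to 1 + 2).** Aldehyde 7 is unmasked from acetal 6. The C1–C10 bond of 6 is cut to the organometallic from bromide 1 and ynoate 2. Syn-carbocupration gives the E enoate as one isomer, which matters because this geometry becomes the C9/C10 relative configuration.

## Alternatives that were turned down

Alternative 1: The C13=C14 bond is read as the retron of a Ramberg–Bäcklund reaction. Ring C of the 3β-bromo Z-oxocene A1 is enlarged by a sulfonyl bridge between C13 and C14 to the nine-membered cyclic sulfone A2. In the forward direction A2 is α-halogenated, base closes the episulfone, the sulfur bridge is extruded and the ring contracts to A1, which a peracid would turn into the target.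
- For: the thioether behind A2 closes by soft sulfur alkylation, the ring enforces the Z olefin, and no metal carbene is involved, so olefin substitution and allyl-ether isomerisation are not issues. A1 already carries the bromide, so its endgame is one step; on this point it is stronger than the chosen route, which needs six steps after ring closure.
- Against: A2 needs the same hindered tertiary ether plus a two-carbon arm ending in sulfur, a leaving group at secondary C13, a macrocyclic thioetherification and an oxidation. That is about five operations for what allylation and metathesis do in two. The strongly basic halogenating medium would act on a substrate holding a secondary bromide, and the site of α-halogenation (C13–H against C14–H2) is open.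
- Comparison: A1 and A2 presuppose the complete bromodecalin, which this plan does not address. The chosen strategy spends its key step there and closes ring C with fewer operations.

Alternative 2: Ring C is cut at C11–C12. Precursor A4 has a phenylsulfonyl-stabilised C11 and, on the C8 oxygen, an ether arm with a C14 allylic carbonate. Zerovalent palladium ionises the carbonate to a C12–C13–C14 π-allyl complex and the C11 carbanion attacks C12, giving the sulfonyl oxocene A3.
- For: a C–C bond closes the ring under nearly neutral conditions with a soft carbanion. The arm arrives as one four-carbon piece, which is more convergent than building C12–C13 on the carbocycle as is done here.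
- Against: the same π-allyl complex can be attacked at C14, which closes a six-membered tetrahydropyran, and that mode should be faster than eight-membered closure. The Z olefin requires reaction through the anti allyl complex. The nucleophilic carbon sits next to C9 between two fully substituted centres, and the sulfone must be removed reductively afterwards.
- Comparison: metathesis of 24 can give only the eight-membered ring, so the chosen route has no ring-size ambiguity. This alternative also leaves the decalin unsolved.

Alternative 3: The C8–O bond is traced to a C8–C15 bond. A peracid inserts oxygen into the ring B-fused cycloheptanone A6 (Baeyer–Villiger), quaternary C8 migrating with retention to give the eight-membered lactone A5.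
- For: the regiochemistry is secure, the configuration at C8 is carried over, and the tertiary C8–O bond is made without alkylating a tertiary alkoxide. On this point it is stronger than the chosen route, whose step 14 is a weak spot.
- Against: A6 requires a 6-7 fused carbocycle with an all-carbon quaternary C8, which is harder to reach than an oxygenated C8. A5 has the wrong oxidation level at C15 and no C13=C14 unsaturation, with C13 an uncontrolled saturated stereocentre. Dehydrogenation beside the carbonyl and removal of the carbonyl would add at least four steps before epoxidation.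
- Comparison: in the chosen strategy the C8–O bond and its configuration are already created in the cycloaddition by the dienol ether geometry. Only the O–C15 alkylation remains.

Key step: step 7

Assumption: the SEGPHOS antipode written in step 3 is taken to be the one that gives the 6S carbinol 9; if the first run (checked by Mosher ester analysis) shows the 6R carbinol, the mirror-image ligand is used with no other change.

## Route

Step 1
Reactants: 1 2-(2-bromoethyl)-1,3-dioxolane; 2 methyl but-2-ynoate
Product: 6 methyl (2E)-5-(1,3-dioxolan-2-yl)-3-methylpent-2-enoate, via Grignard reagent 3 (not isolated), via alkylcopper reagent 4 (not isolated), via alkenylcopper adduct 5 (not isolated)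
Conditions: Mg, THF, 25 °C; CuBr·SMe2 (1.0 equiv), THF/Me2S, −78 °C; then 2, −78 °C; MeOH then aq. NH4Cl, −78 °C → rt
Reagents that add atoms: none
Why: Grignard formation, transmetalation to monovalent copper and syn-carbocupration of the ynoate, followed by protonation of the alkenylcopper with retention, put the new chain and H-9 cis, so the C9=C10 enoate should form as the E isomer only. Quenching at −78 °C prevents equilibration through the allenoate.

Step 2
Reactants: 6 methyl (2E)-5-(1,3-dioxolan-2-yl)-3-methylpent-2-enoate
Product: 7 methyl (2E)-3-methyl-6-oxohex-2-enoate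
Conditions: 1 M aq. HCl, THF, 40 °C
Reagents that add atoms: water, O
Why: Acid-catalysed acetal hydrolysis; the trisubstituted enoate is inert to dilute acid at this temperature.

Step 3
Reactants: 7 methyl (2E)-3-methyl-6-oxohex-2-enoate; 8 3-methylbuta-1,2-diene
Product: 9 methyl (2E,6S)-6-hydroxy-3,7,7-trimethylnona-2,8-dienoate
Conditions: preformed π-allyliridium C,O-benzoate of (S)-SEGPHOS and 4-cyano-3-nitrobenzoic acid (from [Ir(cod)Cl]2, 5 mol %), i-PrOH (2 equiv), PhMe, 50 °C
Reagents that add atoms: none
Why: Krische iridium-catalysed tert-prenylation: the allene is hydrometalated to a 1,1-dimethylallyl-iridium species that adds to the aldehyde through a closed chair at its substituted terminus, forming C3–C4 and the gem-dimethyl C4 together. The chiral bisphosphine selects the aldehyde face and sets C3 (S); the β,β-disubstituted enoate is not reduced.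

Step 4
Reactants: 9 methyl (2E,6S)-6-hydroxy-3,7,7-trimethylnona-2,8-dienoate
Product: 10 methyl (2E,6S)-6-(tert-butyldimethylsilyloxy)-3,7,7-trimethylnona-2,8-dienoate
Conditions: TBSOTf, 2,6-lutidine, CH2Cl2, 0 °C
Reagents that add atoms: tert-butyldimethylsilyl triflate, CC(C)(C)[Si](C)(C)OS(=O)(=O)C(F)(F)F
Why: Silylation of a neopentylic secondary alcohol needs the silyl triflate; the resulting ether is robust enough for every step up to step 16.

Step 5
Reactants: 10 methyl (2E,6S)-6-(tert-butyldimethylsilyloxy)-3,7,7-trimethylnona-2,8-dienoate; 11 pent-4-en-2-one
Product: 12 methyl (2E,6S,8E)-6-(tert-butyldimethylsilyloxy)-3,7,7-trimethyl-11-oxododeca-2,8-dienoate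
Conditions: second-generation Hoveyda–Grubbs catalyst (5 mol %), 11 (4 equiv), 1,4-benzoquinone (10 mol %), CH2Cl2, 40 °C
Reagents that add atoms: none
Why: Olefin cross-metathesis: the vinyl group on quaternary C4 does not homodimerise and couples with the excess of the unhindered partner, the quaternary carbon enforcing E at C5=C6; the trisubstituted enoate is a spectator. Benzoquinone suppresses ruthenium hydride-mediated migration of the β,γ double bond.

Step 6
Reactants: 12 methyl (2E,6S,8E)-6-(tert-butyldimethylsilyloxy)-3,7,7-trimethyl-11-oxododeca-2,8-dienoate
Product: 13 methyl (2E,6S,8E,10Z)-6-(tert-butyldimethylsilyloxy)-3,7,7-trimethyl-11-(triethylsilyloxy)dodeca-2,8,10-trienoate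
Conditions: TESOTf, Et3N, CH2Cl2, −78 → 0 °C; non-acidic work-up
Reagents that add atoms: triethylsilyl triflate, CC[Si](CC)(CC)OS(=O)(=O)C(F)(F)F
Why: Soft enolisation removes a C7 hydrogen, which is both allylic and α to the ketone, and gives the conjugated silyl dienol ether. The silyloxy group should end up cis to C6 (Z at C7=C8), which keeps the C8 methyl group trans to the vinyl residue.

Step 7
Reactants: 13 methyl (2E,6S,8E,10Z)-6-(tert-butyldimethylsilyloxy)-3,7,7-trimethyl-11-(triethylsilyloxy)dodeca-2,8,10-trienoate
Product: 14 methyl 3β-(tert-butyldimethylsilyloxy)-8α-(triethylsilyloxy)drim-6-en-11-oate (trans-octalin; 4,4-dimethyl, 5α-H, 8β-methyl, 9β-CO2Me, 10β-methyl)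
Conditions: PhMe (0.01 M), BHT (cat.), 180 °C, sealed tube, base-washed glass
Reagents that add atoms: none
Why: Thermal, concerted but asynchronous normal-demand [4+2] cycloaddition of the C5=C6–C7=C8 silyloxydiene with the C9=C10 enoate; the closest known class is the type 1 intramolecular Diels–Alder reaction of 1,7,9-decatrienoates to trans-octalins. Ring B closes as the six-membered cycloaddition ring through the new C5–C10 and C8–C9 bonds, and ring A closes at the same time as the six-membered ring spanned by the C1–C4 tether in the fused mode; the tether allows only this regiochemistry, which is also the polarity-matched one (C5 of the dienol ether to the β-carbon C10). C10 and C9: the E enoate adds suprafacially, so the C10 methyl and the C9 ester stay cis. C5 and C8: the diene (E at C5=C6, Z at C7=C8) adds suprafacially, so its two inside groups, H-5 and the silyloxy group, become cis, giving 5α-H with 8α-oxygen and 8β-methyl. The ester-endo transition state links the two pairs: the ester lies cis to the outside groups of the diene (C4 and the C8 methyl), which gives the trans ring fusion and the 9β ester. The absolute sense comes from C3, whose silyloxy group is equatorial in the chair-like tether only when the enoate adds to one diene face, giving the 3β/10β relationship. The step needs endo over exo and one π-face; overlap of the ester with the diene, compression of the tether by the gem-dimethyl C4 and the equatorial preference at C3 are what provide them, and the Z dienol ether has no cis C–H for a 1,5-hydrogen shift, so it tolerates heating.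

Step 8
Reactants: 14 methyl 3β-(tert-butyldimethylsilyloxy)-8α-(triethylsilyloxy)drim-6-en-11-oate
Product: 15 3β-(tert-butyldimethylsilyloxy)-8α-(triethylsilyloxy)drim-6-en-11-ol
Conditions: i-Bu2AlH (3 equiv), CH2Cl2, −78 → 0 °C; aq. potassium sodium tartrate
Reagents that add atoms: none
Why: Hydride reduction of the hindered ester to the primary alcohol; the covalent aluminium alkoxide and the low temperature disfavour silyl migration from O-8 to O-11.

Step 9
Reactants: 15 3β-(tert-butyldimethylsilyloxy)-8α-(triethylsilyloxy)drim-6-en-11-ol
Product: 16 3β-(tert-butyldimethylsilyloxy)-8α-(triethylsilyloxy)drim-6-en-11-al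
Conditions: Dess–Martin periodinane, NaHCO3, CH2Cl2, 0 °C → rt
Reagents that add atoms: none
Why: Dess–Martin oxidation under buffered, non-basic conditions avoids β-elimination of the C8 silyloxy group; the formyl group is already equatorial, so C9 is not at risk of epimerisation.

Step 10
Reactants: 16 3β-(tert-butyldimethylsilyloxy)-8α-(triethylsilyloxy)drim-6-en-11-al; 17 1-(triphenylphosphoranylidene)propan-2-one
Product: 18 (11E)-3β-(tert-butyldimethylsilyloxy)-8α-(triethylsilyloxy)-14,15-dinorlabda-6,11-dien-13-one
Conditions: PhMe, 100 °C
Reagents that add atoms: none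
Why: Wittig olefination with a stabilised ylide forms C11=C12 as the E enone and brings in C12, C13 and C16. The ylide is too weakly basic to eliminate the β-silyloxy group, and addition to a carbonyl is less sensitive to the crowding at C9 than substitution at C11 would be.

Step 11
Reactants: 18 (11E)-3β-(tert-butyldimethylsilyloxy)-8α-(triethylsilyloxy)-14,15-dinorlabda-6,11-dien-13-one
Product: 19 3β-(tert-butyldimethylsilyloxy)-8α-(triethylsilyloxy)-14,15-dinorlabdan-13-one
Conditions: H2 (3 atm), 10% Pd/C, EtOAc, rt
Reagents that add atoms: none
Why: Heterogeneous hydrogenation saturates the enone C=C and the C6=C7 ring olefin in one operation. No stereocentre is created, and the ketone and silyl ethers survive in a neutral aprotic solvent.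

Step 12
Reactants: 19 3β-(tert-butyldimethylsilyloxy)-8α-(triethylsilyloxy)-14,15-dinorlabdan-13-one
Product: 20 3β-(tert-butyldimethylsilyloxy)-8α-(triethylsilyloxy)-15-norlabd-13-ene
Conditions: Ph3PCH3Br, KOtBu, THF, 0 °C → rt
Reagents that add atoms: methyltriphenylphosphonium bromide, C[P+](c1ccccc1)(c1ccccc1)c1ccccc1.[Br-]
Why: Wittig methylenation of an unhindered methyl ketone gives the 1,1-disubstituted olefin whose substituted carbon is C13. Removing the carbonyl before O-8 is freed prevents hemiketal formation.

Step 13
Reactants: 20 3β-(tert-butyldimethylsilyloxy)-8α-(triethylsilyloxy)-15-norlabd-13-ene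
Product: 21 3β-(tert-butyldimethylsilyloxy)-15-norlabd-13-en-8α-ol
Conditions: HF·pyridine, pyridine, THF, 0 °C → rt
Reagents that add atoms: none
Why: Buffered fluoride cleaves the triethylsilyl ether much faster than the tert-butyldimethylsilyl ether on the neopentylic C3 carbinol. The medium is too weakly acidic to add the new tertiary alcohol across the 1,1-disubstituted olefin.

Step 14
Reactants: 21 3β-(tert-butyldimethylsilyloxy)-15-norlabd-13-en-8α-ol; 22 allyl bromide
Product: 24 8α-(allyloxy)-3β-(tert-butyldimethylsilyloxy)-15-norlabd-13-ene, via potassium alkoxide 23 (not isolated)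
Conditions: KH, 18-crown-6 (cat.), THF, 0 °C; then 22, 0 °C → rt
Reagents that add atoms: none
Why: Williamson etherification forms O–C15; the naked potassium alkoxide and a reactive allylic bromide are used because the C8 alkoxide is tertiary and flanked by C9.

Step 15
Reactants: 24 8α-(allyloxy)-3β-(tert-butyldimethylsilyloxy)-15-norlabd-13-ene
Product: 25 (13Z)-3β-(tert-butyldimethylsilyloxy)-8α,15-epoxylabd-13-ene
Conditions: second-generation Grubbs catalyst (10 mol %), 1,4-benzoquinone (20 mol %), PhMe (2 mM), 80 °C
Reagents that add atoms: none
Why: Ring-closing metathesis: the catalyst loads on the allyl ether and closes onto the 1,1-disubstituted olefin, forming C13=C14 in an eight-membered ring that can hold only the Z olefin. The diequatorial C8–O and C9–C11 bonds hold the two chains gauche, which favours cyclisation over oligomerisation.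

Step 16
Reactants: 25 (13Z)-3β-(tert-butyldimethylsilyloxy)-8α,15-epoxylabd-13-ene
Product: 26 (13Z)-8α,15-epoxylabd-13-en-3β-ol
Conditions: Bu4NF, THF, 60 °C
Reagents that add atoms: none
Why: Fluoride cleavage of the hindered silyl ether needs heating; nothing else in 25 reacts with fluoride.

Step 17
Reactants: 26 (13Z)-8α,15-epoxylabd-13-en-3β-ol
Product: 27 (13Z)-8α,15-epoxylabd-13-en-3-one
Conditions: Dess–Martin periodinane, NaHCO3, CH2Cl2, rt
Reagents that add atoms: none
Why: Dess–Martin oxidation of the secondary alcohol; the allylic ether and the trisubstituted olefin are inert to the periodinane.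

Step 18
Reactants: 27 (13Z)-8α,15-epoxylabd-13-en-3-one
Product: 29 (13Z)-8α,15-epoxylabda-2,13-dien-3-yl trifluoromethanesulfonate, via potassium enolate 28 (not isolated)
Conditions: KN(SiMe3)2, THF, −78 °C; then PhNTf2, −78 → 0 °C
Reagents that add atoms: N-phenylbis(trifluoromethanesulfonimide), O=S(=O)(N(c1ccccc1)S(=O)(=O)C(F)(F)F)C(F)(F)F
Why: Enolisation is possible only toward C2 because C4 is quaternary, and O-sulfonylation of the enolate gives the C2=C3 enol triflate as the single regioisomer.

Step 19
Reactants: 29 (13Z)-8α,15-epoxylabda-2,13-dien-3-yl trifluoromethanesulfonate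
Product: 30 (13Z)-3-bromo-8α,15-epoxylabda-2,13-diene
Conditions: Ni(cod)2 (10 mol %), LiBr (3 equiv), DMA/THF (1:3), rt
Reagents that add atoms: lithium bromide, [Li+].[Br-]
Why: Nickel-catalysed halide exchange of an enol triflate: oxidative addition of zerovalent nickel to the C–O bond, triflate-to-bromide exchange and C–Br reductive elimination. No electrophilic bromine is present, so the C13=C14 olefin is untouched.

Step 20
Reactants: 30 (13Z)-3-bromo-8α,15-epoxylabda-2,13-diene
Product: 31 (13R,14S)-3-bromo-8α,15:13,14-diepoxylabd-2-ene
Conditions: mCPBA, NaHCO3, CH2Cl2, 0 °C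
Reagents that add atoms: 3-chloroperbenzoic acid, OOC(=O)c1cccc(Cl)c1
Why: Prilezhaev epoxidation: the trisubstituted C13=C14 olefin is far more nucleophilic than the alkenyl bromide. In both accessible conformers of ring C (C15 anti to the 8β-methyl group, or C15 anti to C7) C11 and the ring oxygen lie on the same face of the olefin, and attack on the open peripheral face should give the 13R,14S oxirane.

Step 21
Reactants: 31 (13R,14S)-3-bromo-8α,15:13,14-diepoxylabd-2-ene
Product: 32 (3S,5R,8R,9R,10S,13R,14S)-3-bromo-8,15:13,14-diepoxylabdane (target)
Conditions: Mn(dpm)3 (10 mol %), PhSiH3, t-BuOOH, i-PrOH, rt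
Reagents that add atoms: none
Why: Mukaiyama-type hydrogen-atom-transfer hydrogenation: the manganese hydride adds a hydrogen atom to C2 and gives the α-bromo C3 radical, never a β-bromo radical, so the halogen is kept. The second hydrogen is delivered axially from the α face, opposite the axial 4β and 10β methyl groups, which leaves bromine equatorial (3β, S); the neutral conditions spare the epoxide and the ether.

## Compound list

1 | 2-(2-bromoethyl)-1,3-dioxolane | BrCCC1OCCO1 | starting material
2 | methyl but-2-ynoate | CC#CC(=O)OC | starting material
3 | [2-(1,3-dioxolan-2-yl)ethyl]magnesium bromide (not isolated) | Br[Mg]CCC1OCCO1 | intermediate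
4 | [2-(1,3-dioxolan-2-yl)ethyl]copper (not isolated) | [Cu]CCC1OCCO1 | intermediate
5 | alkenylcopper adduct, copper on C9 cis to the new chain (not isolated) | COC(=O)/C([Cu])=C(\C)CCC1OCCO1 | intermediate
6 | methyl (2E)-5-(1,3-dioxolan-2-yl)-3-methylpent-2-enoate | COC(=O)/C=C(\C)CCC1OCCO1 | intermediate
7 | methyl (2E)-3-methyl-6-oxohex-2-enoate | COC(=O)/C=C(\C)CCC=O | intermediate
8 | 3-methylbuta-1,2-diene | CC(C)=C=C | starting material
9 | methyl (2E,6S)-6-hydroxy-3,7,7-trimethylnona-2,8-dienoate | C=CC(C)(C)[C@@H](O)CC/C(C)=C/C(=O)OC | intermediate
10 | methyl (2E,6S)-6-(tert-butyldimethylsilyloxy)-3,7,7-trimethylnona-2,8-dienoate | C=CC(C)(C)[C@@H](O[Si](C)(C)C(C)(C)C)CC/C(C)=C/C(=O)OC | intermediate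
11 | pent-4-en-2-one | CC(=O)CC=C | starting material
12 | methyl (2E,6S,8E)-6-(tert-butyldimethylsilyloxy)-3,7,7-trimethyl-11-oxododeca-2,8-dienoate | CC(=O)C/C=C/C(C)(C)[C@@H](O[Si](C)(C)C(C)(C)C)CC/C(C)=C/C(=O)OC | intermediate
13 | methyl (2E,6S,8E,10Z)-6-(tert-butyldimethylsilyloxy)-3,7,7-trimethyl-11-(triethylsilyloxy)dodeca-2,8,10-trienoate | CC(C)(/C=C/C=C(/C)O[Si](CC)(CC)CC)[C@@H](O[Si](C)(C)C(C)(C)C)CC/C(C)=C/C(=O)OC | intermediate
14 | methyl 3β-(tert-butyldimethylsilyloxy)-8α-(triethylsilyloxy)drim-6-en-11-oate | CC1(C)[C@@H](O[Si](C)(C)C(C)(C)C)CC[C@]2(C)[C@@H](C(=O)OC)[C@](C)(O[Si](CC)(CC)CC)C=C[C@@H]12 | intermediate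
15 | 3β-(tert-butyldimethylsilyloxy)-8α-(triethylsilyloxy)drim-6-en-11-ol | CC1(C)[C@@H](O[Si](C)(C)C(C)(C)C)CC[C@]2(C)[C@@H](CO)[C@](C)(O[Si](CC)(CC)CC)C=C[C@@H]12 | intermediate
16 | 3β-(tert-butyldimethylsilyloxy)-8α-(triethylsilyloxy)drim-6-en-11-al | CC1(C)[C@@H](O[Si](C)(C)C(C)(C)C)CC[C@]2(C)[C@@H](C=O)[C@](C)(O[Si](CC)(CC)CC)C=C[C@@H]12 | intermediate
17 | 1-(triphenylphosphoranylidene)propan-2-one | CC(=O)C=P(c1ccccc1)(c1ccccc1)c1ccccc1 | starting material
18 | (11E)-3β-(tert-butyldimethylsilyloxy)-8α-(triethylsilyloxy)-14,15-dinorlabda-6,11-dien-13-one | CC1(C)[C@@H](O[Si](C)(C)C(C)(C)C)CC[C@]2(C)[C@@H](/C=C/C(C)=O)[C@](C)(O[Si](CC)(CC)CC)C=C[C@@H]12 | intermediate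
19 | 3β-(tert-butyldimethylsilyloxy)-8α-(triethylsilyloxy)-14,15-dinorlabdan-13-one | CC1(C)[C@@H](O[Si](C)(C)C(C)(C)C)CC[C@]2(C)[C@@H](CCC(C)=O)[C@](C)(O[Si](CC)(CC)CC)CC[C@@H]12 | intermediate
20 | 3β-(tert-butyldimethylsilyloxy)-8α-(triethylsilyloxy)-15-norlabd-13-ene | CC1(C)[C@@H](O[Si](C)(C)C(C)(C)C)CC[C@]2(C)[C@@H](CCC(C)=C)[C@](C)(O[Si](CC)(CC)CC)CC[C@@H]12 | intermediate
21 | 3β-(tert-butyldimethylsilyloxy)-15-norlabd-13-en-8α-ol | CC1(C)[C@@H](O[Si](C)(C)C(C)(C)C)CC[C@]2(C)[C@@H](CCC(C)=C)[C@](C)(O)CC[C@@H]12 | intermediate
22 | allyl bromide | C=CCBr | starting material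
23 | potassium 8α-alkoxide of 21 (not isolated) | CC1(C)[C@@H](O[Si](C)(C)C(C)(C)C)CC[C@]2(C)[C@@H](CCC(C)=C)[C@](C)([O-])CC[C@@H]12.[K+] | intermediate
24 | 8α-(allyloxy)-3β-(tert-butyldimethylsilyloxy)-15-norlabd-13-ene | CC1(C)[C@@H](O[Si](C)(C)C(C)(C)C)CC[C@]2(C)[C@@H](CCC(C)=C)[C@](C)(OCC=C)CC[C@@H]12 | intermediate
25 | (13Z)-3β-(tert-butyldimethylsilyloxy)-8α,15-epoxylabd-13-ene | CC1(C)[C@@H](O[Si](C)(C)C(C)(C)C)CC[C@]2(C)[C@H]3CC/C(C)=C\CO[C@]3(C)CC[C@@H]12 | intermediate
26 | (13Z)-8α,15-epoxylabd-13-en-3β-ol | CC1(C)[C@@H](O)CC[C@]2(C)[C@H]3CC/C(C)=C\CO[C@]3(C)CC[C@@H]12 | intermediate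
27 | (13Z)-8α,15-epoxylabd-13-en-3-one | CC1(C)C(=O)CC[C@]2(C)[C@H]3CC/C(C)=C\CO[C@]3(C)CC[C@@H]12 | intermediate
28 | potassium C2=C3 enolate of 27 (not isolated) | CC1(C)C([O-])=CC[C@]2(C)[C@H]3CC/C(C)=C\CO[C@]3(C)CC[C@@H]12.[K+] | intermediate
29 | (13Z)-8α,15-epoxylabda-2,13-dien-3-yl trifluoromethanesulfonate | CC1(C)C(OS(=O)(=O)C(F)(F)F)=CC[C@]2(C)[C@H]3CC/C(C)=C\CO[C@]3(C)CC[C@@H]12 | intermediate
30 | (13Z)-3-bromo-8α,15-epoxylabda-2,13-diene | CC1(C)C(Br)=CC[C@]2(C)[C@H]3CC/C(C)=C\CO[C@]3(C)CC[C@@H]12 | intermediate
31 | (13R,14S)-3-bromo-8α,15:13,14-diepoxylabd-2-ene | CC1(C)C(Br)=CC[C@]2(C)[C@H]3CC[C@@]4(C)O[C@H]4CO[C@]3(C)CC[C@@H]12 | intermediate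
32 | (3S,5R,8R,9R,10S,13R,14S)-3-bromo-8,15:13,14-diepoxylabdane | CC1(C)[C@@H](Br)CC[C@]2(C)[C@H]3CC[C@@]4(C)O[C@H]4CO[C@]3(C)CC[C@@H]12 | target

## Step count and least certain steps

Total: 21 steps. Longest linear sequence: 21 steps (1 and 2 to 32); the route is linear, with 8, 11, 17 and 22 added as purchased building blocks.

**Step 7 (key step).** The most likely failure is incomplete endo and π-face selectivity together with a low rate. The desired transition state is the one in which the 4β, 8β and 10β methyl groups begin to meet in 1,3-diaxial positions. The enoate is β,β-disubstituted, C8 carries an inside substituent, and the equatorial preference of a silyloxy group is modest. Long heating can also lead to loss of the enol silyl group. A Lewis acid such as Me2AlCl is a variant of conditions. The fallback changes the mechanism and sets out from 12: deprotonation with KN(SiMe3)2 in THF at −78 °C gives the potassium dienolate, whose oxyanion-accelerated cycloaddition (γ-Michael addition of C5 to C10, then aldol closure of C9 onto C8) should run well below room temperature through the same endo arrangement, held by potassium between the two oxygens. Quenching gives methyl 3β-(tert-butyldimethylsilyloxy)-8α-hydroxydrim-6-en-11-oate F1, and silylation of F1 with TESOTf and 2,6-lutidine returns to the route at 14.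

**Step 5.** The likely failure is migration of the β,γ double bond of 11, or of product 12, into conjugation under ruthenium hydride catalysis. Metathesis of the isomerised ketone would give a chain one carbon short, and the hindered vinyl group of 10 reacts slowly enough for this to compete. The fallback sets out from 10 and couples at the alcohol oxidation level: cross-metathesis with pent-4-en-2-ol, which cannot conjugate, gives methyl (2E,6S,8E)-6-(tert-butyldimethylsilyloxy)-11-hydroxy-3,7,7-trimethyldodeca-2,8-dienoate F2 as a mixture at the new carbinol. Buffered Dess–Martin oxidation of F2 returns to the route at 12.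

**Step 14.** The likely failure is low conversion, because the C8 alkoxide is tertiary, carries an axial methyl group and is flanked by the C9 chain; elimination of the allyl bromide then consumes the base. The fallback sets out from 21 and replaces the substitution by capture of a π-allyl complex: allyl tert-butyl carbonate with Pd(PPh3)4 (zerovalent palladium) in THF at reflux, where the tert-butoxide released in the flask deprotonates the alcohol and the small cationic allyl electrophile is attacked by oxygen. This gives 24 directly, and no compound outside the list is made (F0).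

**Step 15.** The likely failures are isomerisation of the allyl ether to a propenyl ether and intermolecular metathesis, since closing a trisubstituted olefin in an eight-membered ring is slow. The fallback sets out from 24 and changes the ring-closing bond formation to a carbonyl coupling: ozonolysis of both olefins (O3, CH2Cl2, −78 °C; Me2S) gives the keto aldehyde 3β-(tert-butyldimethylsilyloxy)-8α-(2-oxoethoxy)-14,15-dinorlabdan-13-one F3. Intramolecular McMurry coupling of F3 (TiCl3(DME)1.5, Zn–Cu, DME, reflux, slow addition) forms C13=C14, again necessarily Z, and returns to the route at 25.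

**Step 19.** The likely failure is slow oxidative addition to an enol triflate beside the quaternary C4, with reduction to the C2=C3 olefin or opening of the allylic ether by nickel taking over. The fallback sets out from 29 and goes through tin: Pd(PPh3)4, Me3SnSnMe3 and LiCl in THF at reflux give (13Z)-3-(trimethylstannyl)-8α,15-epoxylabda-2,13-diene F4. Ipso-bromodestannylation of F4 with N-bromosuccinimide in CH2Cl2 at −78 °C, which is much faster than attack on the ring olefin, returns to the route at 30.

**Step 20.** The likely failure is poor or reversed facial selectivity, because the prediction rests on a conformational analysis of a flexible eight-membered ring; acid-promoted transannular opening of the product by the ring oxygen is a second risk. The fallback sets out from 30 and delivers oxygen to the other face. N-Bromosuccinimide in aqueous THF forms the bromonium ion on the face a peracid would use, and water opens it at tertiary C13 from the opposite side, giving the bromohydrin (13R,14R)-3,14-dibromo-8α,15-epoxylabd-2-en-13-ol F5. K2CO3 in MeOH closes F5 with inversion at C14 and returns to the route at 31.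

## Further compounds

F1 | step 7 | methyl 3β-(tert-butyldimethylsilyloxy)-8α-hydroxydrim-6-en-11-oate | CC1(C)[C@@H](O[Si](C)(C)C(C)(C)C)CC[C@]2(C)[C@@H](C(=O)OC)[C@](C)(O)C=C[C@@H]12
F2 | step 5 | methyl (2E,6S,8E)-6-(tert-butyldimethylsilyloxy)-11-hydroxy-3,7,7-trimethyldodeca-2,8-dienoate | CC(O)C/C=C/C(C)(C)[C@@H](O[Si](C)(C)C(C)(C)C)CC/C(C)=C/C(=O)OC
F0 | step 14 | none | none
F3 | step 15 | 3β-(tert-butyldimethylsilyloxy)-8α-(2-oxoethoxy)-14,15-dinorlabdan-13-one | CC1(C)[C@@H](O[Si](C)(C)C(C)(C)C)CC[C@]2(C)[C@@H](CCC(C)=O)[C@](C)(OCC=O)CC[C@@H]12
F4 | step 19 | (13Z)-3-(trimethylstannyl)-8α,15-epoxylabda-2,13-diene | CC1(C)C([Sn](C)(C)C)=CC[C@]2(C)[C@H]3CC/C(C)=C\CO[C@]3(C)CC[C@@H]12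
F5 | step 20 | (13R,14R)-3,14-dibromo-8α,15-epoxylabd-2-en-13-ol | CC1(C)C(Br)=CC[C@]2(C)[C@H]3CC[C@@](C)(O)[C@H](Br)CO[C@]3(C)CC[C@@H]12
A1 | alternative 1 | 3β-bromo Z-oxocene, (13Z)-3β-bromo-8α,15-epoxylabd-13-ene | CC1(C)[C@@H](Br)CC[C@]2(C)[C@H]3CC/C(C)=C\CO[C@]3(C)CC[C@@H]12
A2 | alternative 1 | nine-membered cyclic sulfone with sulfur between C13 and C14 (3β-bromo, C13 epimers) | CC1(C)[C@@H](Br)CC[C@]2(C)[C@H]3CCC(C)S(=O)(=O)CCO[C@]3(C)CC[C@@H]12
A3 | alternative 2 | C11-phenylsulfonyl Z-oxocene (3β-silyloxy, C11 epimers) | CC1(C)[C@@H](O[Si](C)(C)C(C)(C)C)CC[C@]2(C)[C@H]3C(S(=O)(=O)c4ccccc4)C/C(C)=C\CO[C@]3(C)CC[C@@H]12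
A4 | alternative 2 | open precursor: C11 phenyl sulfone with the C8 ether arm carrying the C14 allylic methyl carbonate (C14 epimers) | CC1(C)[C@@H](O[Si](C)(C)C(C)(C)C)CC[C@]2(C)[C@@H](CS(=O)(=O)c3ccccc3)[C@](C)(OCC(OC(=O)OC)C(C)=C)CC[C@@H]12
A5 | alternative 3 | eight-membered C15 lactone (3β-silyloxy, C13 epimers) | CC1(C)[C@@H](O[Si](C)(C)C(C)(C)C)CC[C@]2(C)[C@H]3CCC(C)CC(=O)O[C@]3(C)CC[C@@H]12
A6 | alternative 3 | ring B-fused cycloheptanone with the C15 carbonyl on quaternary C8 (3β-silyloxy, C13 epimers) | CC1(C)[C@@H](O[Si](C)(C)C(C)(C)C)CC[C@]2(C)[C@H]3CCC(C)CC(=O)[C@]3(C)CC[C@@H]12
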